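The route rests on cutting the C2–C3 bond of the west dihydrofuran. West C2, a benzylic CH on the furan oxygen, is the fifth atom counted from west C3 (the diarylmethine shared with the seven-membered ring) through two carbons of the central benzene (ring A) and that oxygen. The bond is therefore made by enantioselective 1,5 C–H insertion of a diaryl rhodium carbene into a 4-methoxybenzyl ether, which closes the furan and fixes C3 in one operation. The precursor is a diaryl diazomethane on ring A, flanked by that ether and a tert-butyl acetate arm that later supplies C8 and the seven-membered ring.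

Key step: step 7

Remarks on the chemistry (assumptions):
- Ring A is the central benzene. Its carbons are named by what they carry, going round the ring: the CH2-bearing carbon, the C3-bearing carbon, the west-oxygen carbon, the lone CH, the east-oxygen carbon (para to the C3-bearing carbon), and the east carbon (between the east-oxygen carbon and the CH2-bearing carbon), which ends up bonded to east C3'.
- The west furan consists of the west oxygen, C2 and C3. C8 is the methine of the seven-membered ring that carries a 4-oxyphenyl group. Ring B is the 3,5-dioxygenated ring bonded to C3 through its ipso carbon and to C8 through an ortho carbon. The east furan consists of the east oxygen, C2' and C3'.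
- "Tetracycle" in the names below means ring A fused to the west dihydrofuran and to the seven-membered ring. That ring is made of the CH2-bearing and C3-bearing carbons of ring A, C3, the ipso and one ortho carbon of ring B, C8 and the ring CH2. C2 and C8 each carry a 4-methoxyphenyl group. Ring B carries two methoxy groups, one ortho and one para to its C8-bearing carbon.
- The acetic arm is carried as its tert-butyl ester from step 4 to step 8. Hydrazine would turn a methyl 2-aroylphenylacetate into the acyl hydrazide, which closes onto the neighbouring ketone to a 2,3-benzodiazepin-4-one. The tert-butyl ester should resist this and has no C–H bond within reach of the carbene.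
- Rh2(PTAD)4 is tetrakis[(1-adamantyl)(N-phthalimido)acetato]dirhodium, a carboxylate of divalent rhodium. The route is written for the catalyst enantiomer that gives the (2R,3S) cis product in step 7, and for its mirror image in step 17.
- Grignard reagents 13 and 19 are bought as THF solutions.

Step 1
Reactants: 1 methyl 3,5-dihydroxyphenylacetate; 2 3,5-dimethoxybenzoyl chloride
Product: 3 methyl 2-[2-(3,5-dimethoxybenzoyl)-3,5-dihydroxyphenyl]acetate
Conditions: AlCl3 (3 equiv), ClCH2CH2Cl/PhNO2, 0 °C → 50 °C; dilute HCl work-up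
Reagents that add atoms: none
Why: Friedel–Crafts acylation (O-acylation then Fries shift under AlCl3) should go to the ring carbon ortho to one hydroxyl and para to the other, beside the side chain, as with orcinol-type phenols, and the hydrogen-bonded ortho-hydroxy ketone is the stable isomer.

Step 2
Reactants: 3 methyl 2-[2-(3,5-dimethoxybenzoyl)-3,5-dihydroxyphenyl]acetate
Product: 4 methyl 2-[5-(benzyloxy)-2-(3,5-dimethoxybenzoyl)-3-hydroxyphenyl]acetate
Conditions: BnBr (1.05 equiv), K2CO3, acetone, reflux
Reagents that add atoms: benzyl bromide, BrCc1ccccc1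
Why: Williamson etherification should take only the free, more acidic hydroxyl para to the ketone, because the ortho hydroxyl is held in a hydrogen bond to the carbonyl group.

Step 3
Reactants: 4 methyl 2-[5-(benzyloxy)-2-(3,5-dimethoxybenzoyl)-3-hydroxyphenyl]acetate; 5 4-methoxybenzyl chloride
Product: 7 2-[5-(benzyloxy)-2-(3,5-dimethoxybenzoyl)-3-[(4-methoxybenzyl)oxy]phenyl]acetic acid, via PMB-ether methyl ester 6 (not isolated)
Conditions: K2CO3, DMF, 60 °C; then LiOH, H2O/MeOH, rt; dilute HCl to pH 4
Reagents that add atoms: lithium hydroxide, [Li+].[OH-]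
Why: Williamson etherification of the chelated phenol under more forcing conditions is followed in the same flask by saponification of the methyl arylacetate, so that no methyl ester is present when hydrazine is used.

Step 4
Reactants: 7 2-[5-(benzyloxy)-2-(3,5-dimethoxybenzoyl)-3-[(4-methoxybenzyl)oxy]phenyl]acetic acid
Product: 8 tert-butyl 2-[5-(benzyloxy)-2-(3,5-dimethoxybenzoyl)-3-[(4-methoxybenzyl)oxy]phenyl]acetate
Conditions: Me2NCH(Ot-Bu)2 (4 equiv), toluene, 80 °C
Reagents that add atoms: N,N-dimethylformamide di-tert-butyl acetal, CN(C)C(OC(C)(C)C)OC(C)(C)C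
Why: tert-Butyl ester formation by O-alkylation of the carboxylic acid with the formamide acetal is neutral and leaves the acid-labile 4-methoxybenzyl ether and the ketone alone.

Step 5
Reactants: 8 tert-butyl 2-[5-(benzyloxy)-2-(3,5-dimethoxybenzoyl)-3-[(4-methoxybenzyl)oxy]phenyl]acetate
Product: 9 tert-butyl 2-[5-(benzyloxy)-2-[(3,5-dimethoxyphenyl)(hydrazinylidene)methyl]-3-[(4-methoxybenzyl)oxy]phenyl]acetate (E/Z mixture)
Conditions: N2H4 (anhydrous, 20 equiv), AcOH (cat.), EtOH, 90 °C, sealed tube
Reagents that add atoms: hydrazine, NN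
Why: Hydrazone condensation of the hindered diaryl ketone needs forcing conditions, which the tert-butyl ester should survive because it resists hydrazinolysis and ring closure by the weakly nucleophilic hydrazone nitrogen.

Step 6
Reactants: 9 tert-butyl 2-[5-(benzyloxy)-2-[(3,5-dimethoxyphenyl)(hydrazinylidene)methyl]-3-[(4-methoxybenzyl)oxy]phenyl]acetate
Product: 10 tert-butyl 2-[5-(benzyloxy)-2-[diazo(3,5-dimethoxyphenyl)methyl]-3-[(4-methoxybenzyl)oxy]phenyl]acetate
Conditions: activated MnO2 (10 equiv), CH2Cl2, 0 °C → rt, dark; filtered through Celite and used at once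
Reagents that add atoms: none
Why: Dehydrogenation of a diaryl ketone hydrazone by MnO2 is the standard mild route to diaryl diazomethanes and touches neither the ethers nor the ester.

Step 7
Reactants: 10 tert-butyl 2-[5-(benzyloxy)-2-[diazo(3,5-dimethoxyphenyl)methyl]-3-[(4-methoxybenzyl)oxy]phenyl]acetate
Product: 11 tert-butyl 2-[(2R,3S)-6-(benzyloxy)-3-(3,5-dimethoxyphenyl)-2-(4-methoxyphenyl)-2,3-dihydro-1-benzofuran-4-yl]acetate (cis)
Conditions: Rh2(PTAD)4 (1 mol%, used as whichever enantiomer delivers 2R,3S), CH2Cl2, −20 °C → 0 °C, slow addition of 10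
Reagents that add atoms: none
Why: Rh2(PTAD)4 expels N2 from 10 to give a donor/donor (diaryl) rhodium carbene, which takes up one C–H bond of the 4-methoxybenzyl CH2 in a concerted, asynchronous three-centre transition state with hydride-transfer character. The closest known reaction type is the dirhodium-catalysed intramolecular C–H insertion of diaryl diazomethanes into benzylic ethers, which gives 2,3-diaryl-2,3-dihydrobenzofurans. The one new ring, the west dihydrofuran, closes by 1,5-insertion, that is by C2–C3 bond formation across the chain carbene carbon–ring A carbon–ring A carbon–oxygen–CH2, with the ring oxygen already in place. C3 (S, as in the target) is set by the chiral carboxylate ligands, which select one face of the carbene, and C2 (R, inverted in step 10) follows from the insertion transition state, which places the two aryl groups cis. The step needs site selectivity and enantioselectivity: the ether CH2 is the only C–H bond five atoms from the carbene carbon (the ester CH2 could only give a four-membered ring, and the benzyl ether and the tert-butyl group are out of reach) and it is activated both by oxygen and by the anisyl ring, while the weakly electrophilic donor/donor carbene should be slow to form a ylide with the hindered ester carbonyl.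

Step 8
Reactants: 11 tert-butyl 2-[(2R,3S)-6-(benzyloxy)-3-(3,5-dimethoxyphenyl)-2-(4-methoxyphenyl)-2,3-dihydro-1-benzofuran-4-yl]acetate
Product: 12 2-[(2R,3S)-6-(benzyloxy)-3-(3,5-dimethoxyphenyl)-2-(4-methoxyphenyl)-2,3-dihydro-1-benzofuran-4-yl]acetaldehyde
Conditions: i-Bu2AlH (1.2 equiv), toluene/CH2Cl2, −78 °C; MeOH, then aqueous potassium sodium tartrate
Reagents that add atoms: none
Why: Partial reduction of the ester by i-Bu2AlH stops at the aldehyde because the tetrahedral aluminate is stable at −78 °C and collapses only on work-up.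

Step 9
Reactants: 12 2-[(2R,3S)-6-(benzyloxy)-3-(3,5-dimethoxyphenyl)-2-(4-methoxyphenyl)-2,3-dihydro-1-benzofuran-4-yl]acetaldehyde; 13 4-methoxyphenylmagnesium bromide
Product: 14 2-[(2R,3S)-6-(benzyloxy)-3-(3,5-dimethoxyphenyl)-2-(4-methoxyphenyl)-2,3-dihydro-1-benzofuran-4-yl]-1-(4-methoxyphenyl)ethan-1-ol (both carbinol epimers)
Conditions: 4-MeOC6H4MgBr (1.5 equiv), THF, −78 °C → 0 °C; aqueous NH4Cl
Reagents that add atoms: none
Why: Grignard addition to the aldehyde at low temperature outruns enolisation, and the new carbinol centre needs no control because it is ionised in step 10.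

Step 10
Reactants: 14 2-[(2R,3S)-6-(benzyloxy)-3-(3,5-dimethoxyphenyl)-2-(4-methoxyphenyl)-2,3-dihydro-1-benzofuran-4-yl]-1-(4-methoxyphenyl)ethan-1-ol
Product: 15 (2S,3S,8S)-tetracycle benzyl ether (west furan trans, benzyloxy on the east-oxygen carbon of ring A)
Conditions: TFA (10 equiv), CH2Cl2 (0.01 M), 0 °C → rt, until the cis west furan is consumed
Reagents that add atoms: none
Why: TFA ionises the carbinol to the 4-methoxybenzylic cation (any stilbene formed by proton loss re-enters by protonation), which ring B attacks through its carbon ortho to one methoxy group and para to the other in an intramolecular Friedel–Crafts alkylation, as in the acid cyclisation of ε-viniferin-type stilbenes to this ring system; C8 should form as S, with the anisyl group pseudo-equatorial and turned away from the neighbouring ring B methoxy group, and reversible ionisation of the C2–O bond to the 4-methoxybenzylic cation takes the west furan to the more stable trans isomer (C2 from R to S, C3 untouched).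

Step 11
Reactants: 15 (2S,3S,8S)-tetracycle benzyl ether
Product: 16 (2S,3S,8S)-tetracycle phenol (free hydroxyl on the east-oxygen carbon of ring A)
Conditions: H2 (1 atm), 10% Pd/C, EtOAc/MeOH, rt, stopped after one equivalent of H2
Reagents that add atoms: none
Why: Hydrogenolysis of the aryl benzyl ether on Pd/C is much faster than cleavage of the hindered ring C2–O bond, so the phenol is freed without touching the furan.

Step 12
Reactants: 16 (2S,3S,8S)-tetracycle phenol
Product: 17 (2S,3S,8S)-tetracycle salicylaldehyde (formyl group on the east carbon of ring A, hydroxyl beside it)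
Conditions: MgCl2 (3 equiv), Et3N (6 equiv), (CH2O)n (10 equiv), MeCN, reflux; dilute HCl
Reagents that add atoms: formaldehyde (as paraformaldehyde), C=O
Why: In the magnesium-mediated ortho-formylation (Casnati–Skattebøl) the magnesium phenoxide delivers formaldehyde only to an ortho carbon of its own ring, the east carbon (para to the west oxygen) being favoured over the lone CH (between two oxygens) as with 3-alkoxyphenols, and a second formaldehyde oxidises the hydroxymethyl group to the aldehyde.

Step 13
Reactants: 17 (2S,3S,8S)-tetracycle salicylaldehyde; 5 4-methoxybenzyl chloride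
Product: 18 (2S,3S,8S)-tetracycle aldehyde 4-methoxybenzyl ether (formyl group on the east carbon, 4-methoxybenzyloxy group on the east-oxygen carbon)
Conditions: K2CO3, DMF, 50 °C
Reagents that add atoms: none
Why: Williamson etherification of the salicylaldehyde-type phenol installs the CH2 that becomes east C2'.

Step 14
Reactants: 18 (2S,3S,8S)-tetracycle aldehyde 4-methoxybenzyl ether; 19 3,5-dimethoxyphenylmagnesium bromide
Product: 20 (2S,3S,8S)-tetracycle diarylcarbinol ((3,5-dimethoxyphenyl)(hydroxy)methyl group on the east carbon, 4-methoxybenzyloxy group beside it; both carbinol epimers)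
Conditions: 3,5-(MeO)2C6H3MgBr (2 equiv), THF, 0 °C; aqueous NH4Cl
Reagents that add atoms: none
Why: Grignard addition to the aryl aldehyde gives the diarylcarbinol, whose configuration is irrelevant because the carbinol is oxidised in step 15.

Step 15
Reactants: 20 (2S,3S,8S)-tetracycle diarylcarbinol
Product: 21 (2S,3S,8S)-tetracycle diaryl ketone (3,5-dimethoxybenzoyl group on the east carbon, 4-methoxybenzyloxy group beside it)
Conditions: Dess–Martin periodinane (1.5 equiv), CH2Cl2, rt
Reagents that add atoms: none
Why: Dess–Martin oxidation converts the doubly benzylic carbinol into the diaryl ketone under neutral conditions that spare the benzylic ethers and the electron-rich rings.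

Step 16
Reactants: 21 (2S,3S,8S)-tetracycle diaryl ketone
Product: 22 (2S,3S,8S)-tetracycle hydrazone (E/Z mixture)
Conditions: N2H4 (anhydrous, 30 equiv), AcOH (cat.), n-BuOH, 110 °C, sealed tube
Reagents that add atoms: hydrazine, NN
Why: Hydrazone condensation as in step 5, on a substrate that contains only ethers and therefore tolerates the forcing conditions the hindered ketone needs.

Step 17
Reactants: 22 (2S,3S,8S)-tetracycle hydrazone
Product: 24 (2S,3S,8S,2'S,3'R)-heptamethyl ether of the target skeleton having a cis east furan, via east diazo compound 23 (not isolated)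
Conditions: MnO2 (10 equiv), CH2Cl2, 0 °C → rt; filtered; then Rh2(PTAD)4 (2 mol%, the enantiomer that gives the 2'S,3'R configuration), CH2Cl2, −20 °C → 0 °C
Reagents that add atoms: none
Why: MnO2 gives the diazo compound and Rh2(PTAD)4, here the mirror image of the step 7 catalyst, effects the same 1,5 C–H insertion into the new 4-methoxybenzyl ether, so catalyst control sets C3' as R with C2' cis to it (S), the sense opposite to the west furan, while the C8–H bond, although also five atoms away, cannot reach the carbene without bridging the seven-membered ring across ring A.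

Step 18
Reactants: 24 (2S,3S,8S,2'S,3'R)-heptamethyl ether of the target skeleton having a cis east furan
Product: 25 CNP0136963.1, the (2S,3S,8S,2'R,3'R)-heptaphenol
Conditions: BBr3 (15 equiv), CH2Cl2, −78 °C → rt; MeOH, then water
Reagents that add atoms: none
Why: BBr3 cleaves all seven aryl methyl ethers (Lewis acid demethylation) and ionises the C2'–O bond reversibly to the 4-oxybenzylic cation, so the east furan should reclose to the more stable trans isomer (C2' from S to R) while C3', C2, C3 and C8 stay as set.

Compound list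
1 | methyl 3,5-dihydroxyphenylacetate | COC(=O)Cc1cc(O)cc(O)c1 | starting material
2 | 3,5-dimethoxybenzoyl chloride | COc1cc(OC)cc(C(=O)Cl)c1 | starting material
3 | methyl 2-[2-(3,5-dimethoxybenzoyl)-3,5-dihydroxyphenyl]acetate | COC(=O)Cc1cc(O)cc(O)c1C(=O)c1cc(OC)cc(OC)c1 | intermediate
4 | methyl 2-[5-(benzyloxy)-2-(3,5-dimethoxybenzoyl)-3-hydroxyphenyl]acetate | COC(=O)Cc1cc(OCc2ccccc2)cc(O)c1C(=O)c1cc(OC)cc(OC)c1 | intermediate
5 | 4-methoxybenzyl chloride | COc1ccc(CCl)cc1 | starting material
6 | methyl 2-[5-(benzyloxy)-2-(3,5-dimethoxybenzoyl)-3-[(4-methoxybenzyl)oxy]phenyl]acetate | COC(=O)Cc1cc(OCc2ccccc2)cc(OCc2ccc(OC)cc2)c1C(=O)c1cc(OC)cc(OC)c1 | intermediate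
7 | 2-[5-(benzyloxy)-2-(3,5-dimethoxybenzoyl)-3-[(4-methoxybenzyl)oxy]phenyl]acetic acid | OC(=O)Cc1cc(OCc2ccccc2)cc(OCc2ccc(OC)cc2)c1C(=O)c1cc(OC)cc(OC)c1 | intermediate
8 | tert-butyl 2-[5-(benzyloxy)-2-(3,5-dimethoxybenzoyl)-3-[(4-methoxybenzyl)oxy]phenyl]acetate | CC(C)(C)OC(=O)Cc1cc(OCc2ccccc2)cc(OCc2ccc(OC)cc2)c1C(=O)c1cc(OC)cc(OC)c1 | intermediate
9 | tert-butyl 2-[5-(benzyloxy)-2-[(3,5-dimethoxyphenyl)(hydrazinylidene)methyl]-3-[(4-methoxybenzyl)oxy]phenyl]acetate (E/Z mixture) | CC(C)(C)OC(=O)Cc1cc(OCc2ccccc2)cc(OCc2ccc(OC)cc2)c1C(=NN)c1cc(OC)cc(OC)c1 | intermediate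
10 | tert-butyl 2-[5-(benzyloxy)-2-[diazo(3,5-dimethoxyphenyl)methyl]-3-[(4-methoxybenzyl)oxy]phenyl]acetate | CC(C)(C)OC(=O)Cc1cc(OCc2ccccc2)cc(OCc2ccc(OC)cc2)c1C(=[N+]=[N-])c1cc(OC)cc(OC)c1 | intermediate
11 | tert-butyl 2-[(2R,3S)-6-(benzyloxy)-3-(3,5-dimethoxyphenyl)-2-(4-methoxyphenyl)-2,3-dihydro-1-benzofuran-4-yl]acetate (cis) | CC(C)(C)OC(=O)Cc1cc(OCc2ccccc2)cc2c1[C@H](c1cc(OC)cc(OC)c1)[C@H](c1ccc(OC)cc1)O2 | intermediate
12 | 2-[(2R,3S)-6-(benzyloxy)-3-(3,5-dimethoxyphenyl)-2-(4-methoxyphenyl)-2,3-dihydro-1-benzofuran-4-yl]acetaldehyde | O=CCc1cc(OCc2ccccc2)cc2c1[C@H](c1cc(OC)cc(OC)c1)[C@H](c1ccc(OC)cc1)O2 | intermediate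
13 | 4-methoxyphenylmagnesium bromide | COc1ccc([Mg]Br)cc1 | starting material
14 | 2-[(2R,3S)-6-(benzyloxy)-3-(3,5-dimethoxyphenyl)-2-(4-methoxyphenyl)-2,3-dihydro-1-benzofuran-4-yl]-1-(4-methoxyphenyl)ethan-1-ol (both carbinol epimers) | COc1ccc(C(O)Cc2cc(OCc3ccccc3)cc3c2[C@H](c2cc(OC)cc(OC)c2)[C@H](c2ccc(OC)cc2)O3)cc1 | intermediate
15 | (2S,3S,8S)-tetracycle benzyl ether (west furan trans; benzyloxy on the east-oxygen carbon of ring A; C2 and C8 carry 4-methoxyphenyl; ring B carries two methoxy groups) | COc1ccc([C@@H]2Cc3c4c(cc(OCc5ccccc5)c3)O[C@H](c3ccc(OC)cc3)[C@H]4c3cc(OC)cc(OC)c32)cc1 | intermediate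
16 | (2S,3S,8S)-tetracycle phenol (free hydroxyl on the east-oxygen carbon of ring A) | COc1ccc([C@@H]2Cc3c4c(cc(O)c3)O[C@H](c3ccc(OC)cc3)[C@H]4c3cc(OC)cc(OC)c32)cc1 | intermediate
17 | (2S,3S,8S)-tetracycle salicylaldehyde (formyl group on the east carbon of ring A, hydroxyl beside it) | COc1ccc([C@@H]2Cc3c4c(cc(O)c3C=O)O[C@H](c3ccc(OC)cc3)[C@H]4c3cc(OC)cc(OC)c32)cc1 | intermediate
18 | (2S,3S,8S)-tetracycle aldehyde 4-methoxybenzyl ether (formyl group on the east carbon, 4-methoxybenzyloxy group on the east-oxygen carbon) | COc1ccc([C@@H]2Cc3c4c(cc(OCc5ccc(OC)cc5)c3C=O)O[C@H](c3ccc(OC)cc3)[C@H]4c3cc(OC)cc(OC)c32)cc1 | intermediate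
19 | 3,5-dimethoxyphenylmagnesium bromide | COc1cc(OC)cc([Mg]Br)c1 | starting material
20 | (2S,3S,8S)-tetracycle diarylcarbinol ((3,5-dimethoxyphenyl)(hydroxy)methyl group on the east carbon, 4-methoxybenzyloxy group beside it; both carbinol epimers) | COc1ccc([C@@H]2Cc3c4c(cc(OCc5ccc(OC)cc5)c3C(O)c3cc(OC)cc(OC)c3)O[C@H](c3ccc(OC)cc3)[C@H]4c3cc(OC)cc(OC)c32)cc1 | intermediate
21 | (2S,3S,8S)-tetracycle diaryl ketone (3,5-dimethoxybenzoyl group on the east carbon, 4-methoxybenzyloxy group beside it) | COc1ccc([C@@H]2Cc3c4c(cc(OCc5ccc(OC)cc5)c3C(=O)c3cc(OC)cc(OC)c3)O[C@H](c3ccc(OC)cc3)[C@H]4c3cc(OC)cc(OC)c32)cc1 | intermediate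
22 | (2S,3S,8S)-tetracycle hydrazone ((3,5-dimethoxyphenyl)(hydrazinylidene)methyl group on the east carbon, 4-methoxybenzyloxy group beside it; E/Z mixture) | COc1ccc([C@@H]2Cc3c4c(cc(OCc5ccc(OC)cc5)c3C(=NN)c3cc(OC)cc(OC)c3)O[C@H](c3ccc(OC)cc3)[C@H]4c3cc(OC)cc(OC)c32)cc1 | intermediate
23 | (2S,3S,8S)-tetracycle diazo compound (diazo(3,5-dimethoxyphenyl)methyl group on the east carbon, 4-methoxybenzyloxy group beside it) | COc1ccc([C@@H]2Cc3c4c(cc(OCc5ccc(OC)cc5)c3C(=[N+]=[N-])c3cc(OC)cc(OC)c3)O[C@H](c3ccc(OC)cc3)[C@H]4c3cc(OC)cc(OC)c32)cc1 | intermediate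
24 | (2S,3S,8S,2'S,3'R)-heptamethyl ether of the target skeleton, east furan cis | COc1ccc([C@@H]2Cc3c4c(cc5c3[C@@H](c3cc(OC)cc(OC)c3)[C@@H](c3ccc(OC)cc3)O5)O[C@H](c3ccc(OC)cc3)[C@H]4c3cc(OC)cc(OC)c32)cc1 | intermediate
25 | CNP0136963.1, (2S,3S,8S,2'R,3'R)-heptaphenol, both furans trans | Oc1ccc([C@@H]2Cc3c4c(cc5c3[C@@H](c3cc(O)cc(O)c3)[C@H](c3ccc(O)cc3)O5)O[C@H](c3ccc(O)cc3)[C@H]4c3cc(O)cc(O)c32)cc1 | target

Total step count: 18. Longest linear sequence: 18 steps (1 to 25); the route is fully linear, and 2, 5, 13 and 19 enter as bought.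

Steps most likely to fail

1. Step 7. The carbene-bearing ring carries two ortho substituents, so enantiofacial discrimination by the catalyst may erode, and part of the carbene may be diverted to the ester carbonyl. The fallback replaces catalyst control by resolution; it sets out from phenol 16 of insufficient enantiomeric purity (reached through steps 8–11) and comes back at 16. The impure 16 is acylated with (1R,2S,5R)-menthyl chloroformate (Et3N, DMAP, CH2Cl2) to give the (1R,2S,5R)-menthyl carbonate F1. The diastereomeric carbonates are separated by crystallisation or chromatography. K2CO3 in MeOH then cleaves F1 and returns 16 as a single enantiomer.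

2. Step 10. The cation may stay as the stilbene after proton loss or alkylate a second molecule instead of closing the ring, or ring B may add to the wrong face so that C8 forms as the wrong epimer. The fallback sets out from ester 11, makes C8 by hydride delivery instead of by C–C bond formation, and comes back at 15. TFA (CH2Cl2, rt) cleaves the tert-butyl ester and inverts C2 to give the trans acid F2. TFAA (0 °C → rt) in the same flask converts it into the mixed trifluoroacetic anhydride F3, which acylates ring B intramolecularly (Friedel–Crafts acylation) to give the seven-ring ketone F4. Reagent 13 with CeCl3 (THF, −78 °C) adds to the ketone to give the C8 tertiary carbinol F5. Ionic hydrogenation (Et3SiH, TFA, CH2Cl2, −40 °C) reduces the doubly benzylic cation from the less hindered face and returns to 15.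

3. Step 16 (the same concern applies, on a simpler substrate, to step 5). Condensation of hydrazine with a diaryl ketone flanked by two ortho substituents on a large, electron-rich substrate may stall or stop at the azine. The fallback sets out from aldehyde 17, avoids both the hydrazone and the second insertion of step 17, and comes back at 25. Excess 19 (3 equiv, THF, 0 °C) adds to 17 to give the o-hydroxybenzhydrol F6. p-Toluenesulfinic acid (CH2Cl2, rt) replaces the benzylic hydroxyl to give the sulfone F7. Cs2CO3 (MeCN, rt) eliminates sulfinate to the o-quinone methide F8 and deprotonates (4-methoxybenzyl)dimethylsulfonium tetrafluoroborate to the sulfur ylide. Their formal [4+1] annulation (conjugate addition, then ring closure with loss of dimethyl sulfide) gives the trans east furan, that is the all-trans heptamethyl ether F9. BBr3 as in step 18 then gives 25. Face selection in this annulation rests on the substrate alone, which is why it is the fallback and not the route.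

Further compounds
F1 | step 7 | (1R,2S,5R)-menthyl carbonate of (2S,3S,8S)-tetracycle phenol 16 | COc1ccc([C@@H]2Cc3c4c(cc(OC(=O)O[C@@H]5C[C@H](C)CC[C@H]5C(C)C)c3)O[C@H](c3ccc(OC)cc3)[C@H]4c3cc(OC)cc(OC)c32)cc1
F2 | step 10 | 2-[(2S,3S)-6-(benzyloxy)-3-(3,5-dimethoxyphenyl)-2-(4-methoxyphenyl)-2,3-dihydro-1-benzofuran-4-yl]acetic acid (trans) | OC(=O)Cc1cc(OCc2ccccc2)cc2c1[C@H](c1cc(OC)cc(OC)c1)[C@@H](c1ccc(OC)cc1)O2
F3 | step 10 | mixed anhydride of the trans acid and trifluoroacetic acid (not isolated) | O=C(Cc1cc(OCc2ccccc2)cc2c1[C@H](c1cc(OC)cc(OC)c1)[C@@H](c1ccc(OC)cc1)O2)OC(=O)C(F)(F)F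
F4 | step 10 | (2S,3S)-seven-ring ketone benzyl ether (C8 as C=O, west furan trans) | O=C2Cc3c4c(cc(OCc5ccccc5)c3)O[C@H](c3ccc(OC)cc3)[C@H]4c3cc(OC)cc(OC)c32
F5 | step 10 | (2S,3S)-C8 tertiary carbinol benzyl ether (8-hydroxy-8-(4-methoxyphenyl), both C8 epimers) | COc1ccc(C2(O)Cc3c4c(cc(OCc5ccccc5)c3)O[C@H](c3ccc(OC)cc3)[C@H]4c3cc(OC)cc(OC)c32)cc1
F6 | step 16 | (2S,3S,8S)-tetracycle o-hydroxybenzhydrol ((3,5-dimethoxyphenyl)(hydroxy)methyl group on the east carbon, free hydroxyl beside it; both carbinol epimers) | COc1ccc([C@@H]2Cc3c4c(cc(O)c3C(O)c3cc(OC)cc(OC)c3)O[C@H](c3ccc(OC)cc3)[C@H]4c3cc(OC)cc(OC)c32)cc1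
F7 | step 16 | (2S,3S,8S)-tetracycle sulfone ((3,5-dimethoxyphenyl)(4-methylbenzenesulfonyl)methyl group on the east carbon, free hydroxyl beside it; both epimers) | COc1ccc([C@@H]2Cc3c4c(cc(O)c3C(c3cc(OC)cc(OC)c3)S(=O)(=O)c3ccc(C)cc3)O[C@H](c3ccc(OC)cc3)[C@H]4c3cc(OC)cc(OC)c32)cc1
F8 | step 16 | (2S,3S,8S)-tetracycle o-quinone methide (ring A as a dienone with an exocyclic 3,5-dimethoxybenzylidene group on the east carbon; not isolated) | COc1ccc([C@@H]2CC3=C4C(=CC(=O)C3=Cc3cc(OC)cc(OC)c3)O[C@H](c3ccc(OC)cc3)[C@H]4c3cc(OC)cc(OC)c32)cc1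
F9 | step 16 | (2S,3S,8S,2'R,3'R)-heptamethyl ether of the target, both furans trans | COc1ccc([C@@H]2Cc3c4c(cc5c3[C@@H](c3cc(OC)cc(OC)c3)[C@H](c3ccc(OC)cc3)O5)O[C@H](c3ccc(OC)cc3)[C@H]4c3cc(OC)cc(OC)c32)cc1
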